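5 questions stand on 4 flasks that differ in how the reagents go in.

* the flask with the highest share of target in target plus other capture product ("all alike" if they lie within 1.5 percentage points) (autumn / midnight / dawn / summer / all alike)
* share of target in target plus other capture product at the end, autumn
* share of target in target plus other capture product at the end, midnight
* share of target in target plus other capture product at the end, dawn
* share of target in target plus other capture product at the end, summer

| flask | substrate | first nucleophile | solid second nucleophile | remark | time |
|---|---|---|---|---|---|
| south | 0.10 M | 1.1 equiv | 0.80 equiv | run made earlier |  |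
| east | 0.10 M | 1.5 equiv | 0.80 equiv | run made earlier |  |
| north-east | 0.10 M | 2.4 equiv | 0.80 equiv | run made earlier |  |
| north-west | 0.10 M | 1.1 equiv | 0.40 equiv | run made earlier |  |
| autumn | 0.10 M | 1.10 equiv (fed, over 2.0 h) | 0.800 equiv | all else is in the flask from the start; the feed brings no volume worth counting | 2.5 h |
| midnight | 0.10 M | 1.10 equiv | 0.800 equiv | everything together at the start | 2.5 h |
| dawn | 0.10 M (fed, over 2.0 h) | 1.10 equiv | 0.800 equiv | all else is in the flask from the start; the feed brings no volume worth counting | 2.5 h |
| summer | 0.10 M | 1.10 equiv (in portions, 5, over 2.0 h) | 0.800 equiv | first portion at the start, last at 2.0 h | 2.5 h |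

south run (percent of the substrate charged)

| time / min | target / % | other capture product / % |
|---|---|---|
| 6.00 | 1.7 | 0.3 |
| 20.0 | 5.7 | 3.9 |
| 30.0 | 9.0 | 6.6 |
| 50.0 | 14.1 | 13.3 |
| 60.0 | 15.4 | 15.8 |
| 90.0 | 18.8 | 23.0 |

east run (percent of the substrate charged)

| time / h | target / % | other capture product / % |
|---|---|---|
| 0.500 | 10.6 | 5.9 |
| 1.00 | 17.8 | 14.3 |
| 1.50 | 21.1 | 20.0 |
| 2.00 | 25.4 | 24.9 |
| 2.50 | 28.6 | 26.4 |
| 3.00 | 31.2 | 27.8 |

north-east run (percent of the substrate charged)

| time / h | target / % | other capture product / % |
|---|---|---|
| 0.200 | 5.0 | 0.7 |
| 0.667 | 16.3 | 6.6 |
| 1.00 | 20.8 | 10.5 |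
| 1.50 | 24.5 | 15.7 |
| 2.50 | 33.0 | 21.0 |
| 3.00 | 36.5 | 20.9 |

north-west run (percent of the substrate charged)

| time / h | target / % | other capture product / % |
|---|---|---|
| 0.250 | 3.5 | 2.3 |
| 0.417 | 8.8 | 4.6 |
| 0.833 | 13.1 | 13.4 |
| 1.50 | 22.1 | 17.8 |
| 3.00 | 37.4 | 17.5 |

(standard deviation of a reading: 0.5 percentage points)

- the earlier runs were read with a standard deviation of 0.5 percentage points
- at the start none of the solid second nucleophile is in solution

The readings give one clock to watch. In the north-east run the other capture product stands at 21.0% after 2.50 h and 20.9% after 3.00 h, a stall within the scatter. Reading that stall as the end of the solid's supply gives the supply rate, the charge of solid second nucleophile per hour until the stall: 0.0320 M h⁻¹. The window of a charge is that charge divided by this rate. For the north-west run it gives 1.25 h, and that run, not used for the rate, still rises after 0.833 h and stands flat from 1.50 h. For the four flasks the window is 2.50 h, about the asked 2.5 h.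

The intermediate, taken as steady, splits at each moment by the two capture rates, so the share of target (the selectivity) follows [first nucleophile] against [second nucleophile].

Feeding the first nucleophile comes first. The feed of 2.0 h lies inside the window, and before any consumption the mean amount fed in is half the charge, for steady feed and portions alike. By hand, autumn and summer therefore lie together, below midnight.

Feeding the substrate comes next. In dawn the first nucleophile stands at its whole charge from the start, and the solid's clock does not wait for the substrate. At given [first nucleophile] and [second nucleophile], less substrate in the window lowers both captures by the same factor and leaves their split as it is, so my reckoning puts dawn about level with midnight.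

The forecast differs there: midnight first, with autumn 33%, midnight 44%, dawn 41% and summer 35%. Its ground for dawn reads “Dawn keeps the first nucleophile high, but substrate arrives after the early window favouring target”.

The flasks give autumn 32.4%, midnight 44.6%, summer 32.9% and dawn 47.5%, so dawn leads.

    second nucleophile → decomposed reagent (k = 5.90 × 10⁻⁴ s⁻¹)
    target ⇌ isomer of the product (K = 0.585, k = 1.97 × 10⁻⁴ s⁻¹)
    substrate → intermediate (k = 1.35 × 10⁻⁴ s⁻¹)
    first nucleophile + intermediate → target (k = 0.0143 M⁻¹ s⁻¹)
    solid second nucleophile ⇌ second nucleophile, rate k5*(cs5 - [second nucleophile]) while solid is left; crystals form when [second nucleophile] > cs5 (solubility = 0.0620 M, k = 2.49 × 10⁻⁴ s⁻¹)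
    second nucleophile + intermediate → other capture product (k = 0.123 M⁻¹ s⁻¹)

At the end dawn holds 20.6% of other capture product against 31.0% in midnight, and 6.01% of isomer of the product against 11.2%. Near the close of its 2.50 h window, dawn's second nucleophile falls from 0.00772 M after 2.00 h to 0.00109 M after 2.50 h. With 0.320 equiv of solid, the neighbour of autumn has a window of 1.00 h, shorter than its feed, and ends with 19.9% of other capture product and a share of 62.3%.

Readings and results are simulated with constants of no real substance; noise was put on by code.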